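## Analysis of the target

Target 33 is an unbranched C19 fatty acid methyl ester, numbered here from the ester carbon C1 to the brominated alkyne carbon C19. It carries a trans-1,2-disubstituted cyclopropane (C5–C6–C7), a methyl-bearing stereocentre at C8 directly on the ring, a (9E,11E)-diene with a methyl group on C12, a second methyl stereocentre at C16 and a 1-bromoalkyne (C18≡C19). C5, C7 and C8 form a contiguous triad (5R,7R,8R). C16 (S) lies seven carbons away, so the two regions cannot control each other and each half has to be made enantiopure on its own. The bromoalkyne does not survive zerovalent palladium, organometallic reagents or strong base; the diene is sensitive to acid, electrophiles and oxidants; a cation, radical or metal on C4 or C8 next to the ring invites ring opening. The hard part is the triad, because an acyclic stereocentre attached to a trans-cyclopropane is not set by a simple cyclopropanation of an alkene. The second problem is the (E,E)-diene with its trisubstituted C11=C12 bond between two stereochemically loaded halves. The plan rests on two features: C7 and C8 are neighbours and can be read as the carbinol and methyl carbons of a syn crotylation product, and C5 is γ to C7, so a C4 carbonyl can make C5 an enolate carbon that closes ring C5–C6–C7 by displacing an oxygen leaving group on C7.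

## Retrosynthetic reasoning

**C19–Br.** The bromine is put on last, from the silyl-capped alkyne 31. A 1-bromoalkyne would add to zerovalent palladium and would be attacked by the organometallic and basic reagents used earlier, whereas the bulky silyl cap survives all of them. The forward step must exchange silicon for bromine without touching the diene.

**C10–C11.** Compound 31 is cut between two sp2 carbons into alkenyl iodide 20 and terminal alkyne 28. The cut gives two halves of similar size, each with its own stereocentres. The C11=C12 geometry then comes from a syn methylmetalation of 28 and the C9=C10 geometry from an iodo-olefination. The forward reaction has to join the two alkenyl partners with retention on both sides.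

**Right half (C11–C19).** Alkyne 28 comes from iodide 27 by alkylation of an acetylide (C12–C13), and 27 from alcohol 26. The C13 oxygen of 26 arises by oxidative cleavage of the trisubstituted alkene of 24. The protected alkyne of 24 comes, via 22, from one-carbon homologation of the aldehyde of (S)-citronellal 21, which supplies C16 from the chiral pool.

**C9=C10.** Iodide 20 comes from aldehyde 19 by one-carbon iodo-olefination. Aldehyde 19 is unmasked only at this point, from alcohol 18 and silyl ether 17, so that the epimerisable C8 centre is never exposed to base as an α-carbon of an aldehyde.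

**C3–C4.** The C1–C3 ester arm of 17 is attached by a three-carbon Wittig reaction on cyclopropyl aldehyde 14 (giving 15, then 16), followed by metal-free saturation of the new alkene. C4 is kept as a carbonyl electrophile because a cyclopropylmethyl cation, radical or organometal at C4 would open the ring.

**Functional group changes at C4 and C9.** Aldehyde 14 comes from Weinreb amide 13. Its silyloxy group at C9 comes, via alcohol 12, from cleavage of the vinyl group of 10. The vinyl group has to go before the alkene reduction, which would otherwise consume it first, and in 10 it is the only alkene.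

**C5–C7 (key disconnection).** Cyclopropane 10 is opened between C5 and C7 to mesylate 8. This is the only cut that lets C7 and C8 come from one acyclic stereodyad while C5 is set by the ring closure itself. The forward step must alkylate the C5 enolate at C7 with inversion and place the amide trans to the C8 branch.

**C7–C8.** Mesylate 8 comes from hydroxy amide 7 and lactone 6. Lactone 6 is the syn crotylation product of aldehyde 2 with (Z)-but-2-ene 1, which sets C7 and C8 in one reagent-controlled step.

## Alternatives that were turned down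

**Alternative 1:** Sequential cross-coupling at C12.
- Disconnection: C12–C13 and C12–CH3.
- Forward key step: the left-half dibromodiene A1 couples under palladium catalysis first with the right-half alkylzinc iodide A2 at the bromide trans to C10, then with a methylzinc reagent at the remaining bromide, giving the silyl-capped skeleton A3.
- For: it is highly convergent. The right half needs neither an acetylide alkylation nor a methylalumination next to a second alkyne, so it is about one step shorter and avoids that chemoselectivity question.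
- Against: it does not address the C5/C7/C8 triad. A1 still has to be made, with two more carbons and a dibromo-olefination beyond the C9 aldehyde. The second coupling takes place at the hindered bromide cis to the diene chain, where the alkenylpalladium can isomerise or be reduced.
- Comparison: it is stronger on convergence and right-half economy. The chosen plan offers instead a diene geometry fixed by one syn carbometalation and a single palladium event, and above all a solution to the triad.

**Alternative 2:** Directed cyclopropanation.
- Disconnection: C5–C6 and C6–C7, by methylene transfer.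
- Forward key step: the E-allylic alcohol A4 is cyclopropanated by an iodomethylzinc carbenoid under the direction of a chiral boron-based ligand bound to the hydroxyl, giving cyclopropylmethanol A5.
- For: both ring stereocentres are set in one step of a type that is dependable for E-allylic alcohols. The C1–C4 ester chain is present from the start, so no homologation and no alkene reduction are needed.
- Against: in A5 the future C8 is only a CH2OH carbon. Its methyl and alkenyl branches would have to be added next to the finished ring with control relative to C7. That needs a second stereochemistry-inducing operation at a cyclopropylcarbinyl position, where ionisation opens the ring and additions to the aldehyde are only moderately face-selective.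
- Comparison: it is stronger for the ring itself. The chosen plan sets C7 and C8 together with one reagent and relays them to C5, so no stereocentre has to be created beside an existing cyclopropane.

**Alternative 3:** Boronate homologation and olefination at C8.
- Disconnection: C7–C8 and C8–C9.
- Forward key step: the trans-cyclopropyl boronate A6 is combined with an enantioenriched α-lithiated ethyl ester carbenoid and then with a vinyl-lithium reagent. Two 1,2-migrations form C7–C8 and C8–C9 and give A7.
- For: C8 is set by the reagent independently of the ring, so either epimer is accessible. A7 already carries the C1–C4 carbons, so the Wittig and diimide steps would be saved.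
- Against: A6 must itself be enantiopure, which requires a separate asymmetric step and a second source of chirality. A cyclopropyl carbon migrates reluctantly in boronate rearrangements because of its high s-character. The chain end still needs deprotection, oxidation and esterification.
- Comparison: it is stronger in modularity and in avoiding chain homologation. The chosen plan needs only one chirality source for the whole triad, made from inexpensive pinene, and its ring closure belongs to a long-established reaction type.

Key step: step 4

Remark on the chemistry: positions are given by the target locants C1–C19 in all intermediates. The (−)-enantiomer of B-methoxydiisopinocampheylborane, made from (+)-α-pinene, is assumed to deliver the crotyl group to the Si face of aldehyde 2, as it does with other unbranched aliphatic aldehydes. The alkene of 15 and 16 is drawn Z, but its geometry is irrelevant because step 10 saturates it.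

## Route

Step 1
Reactants: 1 (Z)-but-2-ene; 2 methyl 4-oxobutanoate
Product: 6 (5R)-5-[(2R)-but-3-en-2-yl]oxolan-2-one, via (Z)-but-2-enylpotassium 3 (not isolated), via (Z)-crotyldiisopinocampheylborane 4 (not isolated), via hydroxy ester 5 (not isolated)
Conditions: KOt-Bu, n-BuLi, THF, −78 → −45 °C; (−)-Ipc2BOMe, −78 °C; BF3·OEt2; 2, −78 °C; NaBO3·4H2O, THF/H2O, rt; TsOH·H2O (cat.), CH2Cl2, rt
Reagents that add atoms: none
Why: Brown crotylboration through a closed chair (Zimmerman–Traxler) transition state, in which the Z geometry of the crotyl group gives the syn C7/C8 dyad and the isopinocampheyl groups direct attack to the Si face of the aldehyde, so that 5 should be the (4R,5R) isomer. The ester is inert to the allylborane, and the γ-hydroxy ester lactonises under acid catalysis.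

Step 2
Reactants: 6 (5R)-5-[(2R)-but-3-en-2-yl]oxolan-2-one
Product: 7 (4R,5R)-4-hydroxy-N-methoxy-N,5-dimethylhept-6-enamide
Conditions: MeNHOMe·HCl, AlMe3, CH2Cl2, 0 °C → rt; aqueous potassium sodium tartrate; used crude
Reagents that add atoms: N,O-dimethylhydroxylamine hydrochloride, CNOC.Cl
Why: Weinreb amidation of a lactone by the aluminium amide formed from AlMe3 and the amine salt; the acyl–oxygen bond is cleaved, so C7 and C8 are untouched. The hydroxy amide is carried on at once because it can relactonise.

Step 3
Reactants: 7 (4R,5R)-4-hydroxy-N-methoxy-N,5-dimethylhept-6-enamide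
Product: 8 (4R,5R)-N-methoxy-N,5-dimethyl-4-[(methylsulfonyl)oxy]hept-6-enamide
Conditions: MsCl, Et3N, CH2Cl2, −30 → 0 °C; cold aqueous NaHCO3; used crude
Reagents that add atoms: methanesulfonyl chloride, CS(=O)(=O)Cl
Why: O-sulfonylation of a secondary alcohol; the C7–O bond is not broken, so the configuration is retained. Low temperature and immediate use limit displacement of the sulfonate by the neighbouring amide oxygen.

Step 4
Reactants: 8 (4R,5R)-N-methoxy-N,5-dimethyl-4-[(methylsulfonyl)oxy]hept-6-enamide
Product: 10 (1R,2S)-2-[(2R)-but-3-en-2-yl]-N-methoxy-N-methylcyclopropane-1-carboxamide, via lithium enolate 9 (not isolated)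
Conditions: LiN(SiMe3)2 (1.15 equiv), THF, −78 → 0 °C
Reagents that add atoms: none
Why: LiN(SiMe3)2 removes a C5 proton of the Weinreb amide to give the (Z)-lithium enolate 9, whose α-carbon attacks C7 from the side opposite the mesylate and expels methanesulfonate, so the C5–C7 bond and the three-membered ring form in one intramolecular SN2 event. The closest known reaction type is the base-mediated closure of γ-halo and γ-sulfonyloxy esters, amides, ketones and nitriles to cyclopropanecarbonyl compounds. Ring C5–C6–C7 closes in the 3-exo-tet mode, which is fast despite the strain because nucleophile and electrophile are held three atoms apart. C7 is not new but is inverted, as the backside geometry of the displacement demands, and this turns the syn carbinol/methyl pair of 8 into the C7/C8 relationship of the target while C8 is a spectator. The new centre C5 is set in the transition state, where the bulky enolate unit and the branched C8 substituent avoid eclipsing and end up on opposite faces of the ring, which should give the trans isomer. The step needs substitution to win over E2 elimination toward the allylic C8–H and C-alkylation to win over O-alkylation; a small excess of a hindered, weakly nucleophilic base, the lithium counter-ion in THF and low temperature should secure both, since enolisation consumes the base and the intramolecular closure outruns bimolecular processes. Any cis isomer can be converged later, because aldehyde 14 equilibrates to the trans form under mild base.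

Step 5
Reactants: 10 (1R,2S)-2-[(2R)-but-3-en-2-yl]-N-methoxy-N-methylcyclopropane-1-carboxamide
Product: 12 (1R,2S)-2-[(2S)-1-hydroxypropan-2-yl]-N-methoxy-N-methylcyclopropane-1-carboxamide, via aldehyde 11 (not isolated)
Conditions: O3, CH2Cl2/MeOH, −78 °C; NaBH4, −78 → 0 °C
Reagents that add atoms: ozone, [O-][O+]=O
Why: Ozonolysis of the only alkene with reductive work-up; the C9 aldehyde is reduced as it is released, so C8 cannot epimerise, and the Weinreb amide is inert to NaBH4 at this temperature. The change of the C8 descriptor from R to S reflects only a change in substituent priority.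

Step 6
Reactants: 12 (1R,2S)-2-[(2S)-1-hydroxypropan-2-yl]-N-methoxy-N-methylcyclopropane-1-carboxamide
Product: 13 (1R,2S)-2-[(2S)-1-{[tert-butyl(dimethyl)silyl]oxy}propan-2-yl]-N-methoxy-N-methylcyclopropane-1-carboxamide
Conditions: TBSCl, imidazole, CH2Cl2, rt
Reagents that add atoms: tert-butyl(chloro)dimethylsilane, CC(C)(C)[Si](C)(C)Cl
Why: Standard silylation of a primary alcohol; the ether keeps C9 at the alcohol oxidation level through the hydride, ylide and diimide steps.

Step 7
Reactants: 13 (1R,2S)-2-[(2S)-1-{[tert-butyl(dimethyl)silyl]oxy}propan-2-yl]-N-methoxy-N-methylcyclopropane-1-carboxamide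
Product: 14 (1R,2S)-2-[(2S)-1-{[tert-butyl(dimethyl)silyl]oxy}propan-2-yl]cyclopropane-1-carbaldehyde
Conditions: i-Bu2AlH, THF, −78 °C; aqueous potassium sodium tartrate
Reagents that add atoms: none
Why: Hydride reduction of a Weinreb amide stops at the chelated tetrahedral stage and releases the aldehyde on work-up. The ring carbon C5 is slow to enolise, and the trans isomer is the thermodynamically preferred one in any case.

Step 8
Reactants: 14 (1R,2S)-2-[(2S)-1-{[tert-butyl(dimethyl)silyl]oxy}propan-2-yl]cyclopropane-1-carbaldehyde
Product: 15 (3Z)-4-[(1S,2R)-2-[(2S)-1-{[tert-butyl(dimethyl)silyl]oxy}propan-2-yl]cyclopropyl]but-3-enoic acid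
Conditions: (2-carboxyethyl)triphenylphosphonium bromide, NaN(SiMe3)2 (2 equiv per phosphonium salt), THF, −78 → 0 °C; 14, −78 °C → rt; mild acid work-up
Reagents that add atoms: (2-carboxyethyl)triphenylphosphonium bromide, OC(=O)CC[P+](c1ccccc1)(c1ccccc1)c1ccccc1.[Br-]
Why: Wittig olefination with the carboxylate-bearing, non-stabilised ylide adds C1–C3 in one step and forms the C3=C4 bond. The carboxylate blocks deprotonation α to the carbonyl, which would otherwise expel triphenylphosphine.

Step 9
Reactants: 15 (3Z)-4-[(1S,2R)-2-[(2S)-1-{[tert-butyl(dimethyl)silyl]oxy}propan-2-yl]cyclopropyl]but-3-enoic acid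
Product: 16 methyl (3Z)-4-[(1S,2R)-2-[(2S)-1-{[tert-butyl(dimethyl)silyl]oxy}propan-2-yl]cyclopropyl]but-3-enoate
Conditions: TMSCHN2, PhMe/MeOH, 0 °C
Reagents that add atoms: (trimethylsilyl)diazomethane, C[Si](C)(C)C=[N+]=[N-]
Why: Neutral O-methylation of the carboxylic acid; the absence of base avoids migration of the β,γ-double bond.

Step 10
Reactants: 16 methyl (3Z)-4-[(1S,2R)-2-[(2S)-1-{[tert-butyl(dimethyl)silyl]oxy}propan-2-yl]cyclopropyl]but-3-enoate
Product: 17 methyl 4-[(1R,2R)-2-[(2S)-1-{[tert-butyl(dimethyl)silyl]oxy}propan-2-yl]cyclopropyl]butanoate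
Conditions: 2-nitrobenzenesulfonohydrazide, Et3N, CH2Cl2, rt (repeated charges)
Reagents that add atoms: none
Why: Diimide reduction transfers two hydrogens in a concerted, metal-free step, so the alkene next to the cyclopropane is saturated without hydrogenolysis of the ring; ester and silyl ether are inert.

Step 11
Reactants: 17 methyl 4-[(1R,2R)-2-[(2S)-1-{[tert-butyl(dimethyl)silyl]oxy}propan-2-yl]cyclopropyl]butanoate
Product: 18 methyl 4-[(1R,2R)-2-[(2S)-1-hydroxypropan-2-yl]cyclopropyl]butanoate
Conditions: camphorsulfonic acid (cat.), MeOH, 0 °C → rt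
Reagents that add atoms: none
Why: Acid-catalysed methanolysis of a primary silyl ether; in methanol the methyl ester can only be re-formed, and the alkyl cyclopropane is stable to catalytic acid.

Step 12
Reactants: 18 methyl 4-[(1R,2R)-2-[(2S)-1-hydroxypropan-2-yl]cyclopropyl]butanoate
Product: 19 methyl 4-[(1R,2R)-2-[(2S)-1-oxopropan-2-yl]cyclopropyl]butanoate
Conditions: Dess–Martin periodinane, NaHCO3, CH2Cl2, 0 °C → rt; used crude
Reagents that add atoms: none
Why: Dess–Martin oxidation works under buffered, near-neutral conditions, so the α-stereocentre C8 of the new aldehyde should not epimerise if the product is used at once.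

Step 13
Reactants: 19 methyl 4-[(1R,2R)-2-[(2S)-1-oxopropan-2-yl]cyclopropyl]butanoate
Product: 20 methyl 4-[(1R,2R)-2-[(2S,3E)-4-iodobut-3-en-2-yl]cyclopropyl]butanoate
Conditions: CrCl2, CHI3, THF/1,4-dioxane, 0 °C → rt
Reagents that add atoms: iodoform, IC(I)I
Why: Takai olefination through a geminal dichromium species adds C10 and gives the E-alkenyl iodide preferentially, most reliably with α-branched aldehydes. The reagent is non-basic, so C8 is not at risk, and it tolerates the ester.

Step 14
Reactants: 21 (S)-citronellal [(3S)-3,7-dimethyloct-6-enal]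
Product: 22 (4S)-4,8-dimethylnon-7-en-1-yne
Conditions: dimethyl (1-diazo-2-oxopropyl)phosphonate, K2CO3, MeOH, 0 °C → rt
Reagents that add atoms: dimethyl (1-diazo-2-oxopropyl)phosphonate, COP(=O)(OC)C(=[N+]=[N-])C(C)=O
Why: Ohira–Bestmann homologation turns the aldehyde carbon into C18 and adds C19 as a terminal alkyne; the C16 stereocentre is β to the carbonyl and cannot epimerise.

Step 15
Reactants: 22 (4S)-4,8-dimethylnon-7-en-1-yne
Product: 24 [(4S)-4,8-dimethylnon-7-en-1-yn-1-yl]tri(propan-2-yl)silane, via lithium acetylide 23 (not isolated)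
Conditions: n-BuLi, THF, −78 °C; i-Pr3SiCl, −78 °C → rt
Reagents that add atoms: chlorotri(propan-2-yl)silane, CC(C)[Si](Cl)(C(C)C)C(C)C
Why: Deprotonation and C-silylation of a terminal alkyne; the bulky silyl group is chosen because it withstands borohydride, acetylide and organoaluminium reagents that would strip a trimethylsilyl cap.

Step 16
Reactants: 24 [(4S)-4,8-dimethylnon-7-en-1-yn-1-yl]tri(propan-2-yl)silane
Product: 26 (4S)-4-methyl-7-[tri(propan-2-yl)silyl]hept-6-yn-1-ol, via aldehyde 25 (not isolated)
Conditions: O3, CH2Cl2/MeOH, −78 °C (until 24 is consumed); NaBH4, −78 → 0 °C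
Reagents that add atoms: ozone, [O-][O+]=O
Why: Ozone attacks the electron-rich trisubstituted alkene far faster than the hindered silyl alkyne, and the reductive work-up gives the C13 alcohol directly.

Step 17
Reactants: 26 (4S)-4-methyl-7-[tri(propan-2-yl)silyl]hept-6-yn-1-ol
Product: 27 [(4S)-7-iodo-4-methylhept-1-yn-1-yl]tri(propan-2-yl)silane
Conditions: I2, PPh3, imidazole, CH2Cl2, 0 °C → rt
Reagents that add atoms: iodine, II
Why: Appel-type iodination of a primary alcohol through an alkoxyphosphonium ion.

Step 18
Reactants: 27 [(4S)-7-iodo-4-methylhept-1-yn-1-yl]tri(propan-2-yl)silane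
Product: 28 [(4S)-4-methylnona-1,8-diyn-1-yl]tri(propan-2-yl)silane
Conditions: LiC≡CH·H2NCH2CH2NH2, DMSO, rt
Reagents that add atoms: lithium acetylide–ethylenediamine complex, [Li]C#C.NCCN
Why: SN2 alkylation of an acetylide by an unhindered primary iodide in a dipolar aprotic solvent adds C11 and C12; the triisopropylsilyl alkyne is stable to the reagent.

Step 19
Reactants: 28 [(4S)-4-methylnona-1,8-diyn-1-yl]tri(propan-2-yl)silane; 20 methyl 4-[(1R,2R)-2-[(2S,3E)-4-iodobut-3-en-2-yl]cyclopropyl]butanoate
Product: 31 methyl 4-[(1R,2R)-2-[(2R,3E,5E,10S)-6,10-dimethyl-13-[tri(propan-2-yl)silyl]trideca-3,5-dien-12-yn-2-yl]cyclopropyl]butanoate, via alkenylalane 29 (not isolated), via alkenylzinc chloride 30 (not isolated)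
Conditions: 28, AlMe3, Cp2ZrCl2 (cat.), CH2Cl2, 0 °C → rt; volatiles removed; 20, ZnCl2, Pd(PPh3)4 (cat.), THF, rt
Reagents that add atoms: trimethylaluminium, C[Al](C)C
Why: Zirconium-catalysed methylalumination (Negishi carboalumination) adds methyl and aluminium syn across the terminal alkyne, methyl to C12, which fixes the E geometry of C11=C12; the hindered internal silyl alkyne should not react. Transfer to zinc and palladium-catalysed Negishi coupling with 20 then forms C10–C11 with retention on both alkenyl partners. Excess AlMe3 is stripped off first so that the ester of 20 is not attacked.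

Step 20
Reactants: 31 methyl 4-[(1R,2R)-2-[(2R,3E,5E,10S)-6,10-dimethyl-13-[tri(propan-2-yl)silyl]trideca-3,5-dien-12-yn-2-yl]cyclopropyl]butanoate
Product: 33 methyl 4-[(1R,2R)-2-[(2R,3E,5E,10S)-13-bromo-6,10-dimethyltrideca-3,5-dien-12-yn-2-yl]cyclopropyl]butanoate, via silver acetylide 32 (not isolated)
Conditions: AgF, N-bromosuccinimide, MeCN, rt, dark
Reagents that add atoms: N-bromosuccinimide, O=C1CCC(=O)N1Br
Why: Fluoride-assisted silver desilylation of the bulky silyl alkyne gives a silver acetylide, which is brominated at carbon by N-bromosuccinimide (one-pot bromodesilylation). The acetylide should react faster than the diene, and no base or palladium is present to harm the product.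

## Compound list

1 | (Z)-but-2-ene | C/C=C\C | starting material
2 | methyl 4-oxobutanoate | COC(=O)CCC=O | starting material
3 | (Z)-but-2-enylpotassium | C/C=C\C[K] | intermediate
4 | [(2Z)-but-2-en-1-yl]bis[(1R,2S,3R,5R)-2,6,6-trimethylbicyclo[3.1.1]heptan-3-yl]borane | C/C=C\CB([C@@H]1C[C@@H]2C[C@H]([C@H]1C)C2(C)C)[C@@H]1C[C@@H]2C[C@H]([C@H]1C)C2(C)C | intermediate
5 | methyl (4R,5R)-4-hydroxy-5-methylhept-6-enoate | COC(=O)CC[C@@H](O)[C@H](C)C=C | intermediate
6 | (5R)-5-[(2R)-but-3-en-2-yl]oxolan-2-one | O=C1CC[C@@H](O1)[C@H](C)C=C | intermediate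
7 | (4R,5R)-4-hydroxy-N-methoxy-N,5-dimethylhept-6-enamide | CON(C)C(=O)CC[C@@H](O)[C@H](C)C=C | intermediate
8 | (4R,5R)-N-methoxy-N,5-dimethyl-4-[(methylsulfonyl)oxy]hept-6-enamide | CON(C)C(=O)CC[C@@H](OS(C)(=O)=O)[C@H](C)C=C | intermediate
9 | lithium (1Z,4R,5R)-1-[methoxy(methyl)amino]-5-methyl-4-[(methylsulfonyl)oxy]hepta-1,6-dien-1-olate | CON(C)/C(O[Li])=C/C[C@@H](OS(C)(=O)=O)[C@H](C)C=C | intermediate
10 | (1R,2S)-2-[(2R)-but-3-en-2-yl]-N-methoxy-N-methylcyclopropane-1-carboxamide | CON(C)C(=O)[C@@H]1C[C@H]1[C@H](C)C=C | intermediate
11 | (1R,2S)-N-methoxy-N-methyl-2-[(2S)-1-oxopropan-2-yl]cyclopropane-1-carboxamide | CON(C)C(=O)[C@@H]1C[C@H]1[C@H](C)C=O | intermediate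
12 | (1R,2S)-2-[(2S)-1-hydroxypropan-2-yl]-N-methoxy-N-methylcyclopropane-1-carboxamide | CON(C)C(=O)[C@@H]1C[C@H]1[C@H](C)CO | intermediate
13 | (1R,2S)-2-[(2S)-1-{[tert-butyl(dimethyl)silyl]oxy}propan-2-yl]-N-methoxy-N-methylcyclopropane-1-carboxamide | CON(C)C(=O)[C@@H]1C[C@H]1[C@H](C)CO[Si](C)(C)C(C)(C)C | intermediate
14 | (1R,2S)-2-[(2S)-1-{[tert-butyl(dimethyl)silyl]oxy}propan-2-yl]cyclopropane-1-carbaldehyde | O=C[C@@H]1C[C@H]1[C@H](C)CO[Si](C)(C)C(C)(C)C | intermediate
15 | (3Z)-4-[(1S,2R)-2-[(2S)-1-{[tert-butyl(dimethyl)silyl]oxy}propan-2-yl]cyclopropyl]but-3-enoic acid | OC(=O)C/C=C\[C@@H]1C[C@H]1[C@H](C)CO[Si](C)(C)C(C)(C)C | intermediate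
16 | methyl (3Z)-4-[(1S,2R)-2-[(2S)-1-{[tert-butyl(dimethyl)silyl]oxy}propan-2-yl]cyclopropyl]but-3-enoate | COC(=O)C/C=C\[C@@H]1C[C@H]1[C@H](C)CO[Si](C)(C)C(C)(C)C | intermediate
17 | methyl 4-[(1R,2R)-2-[(2S)-1-{[tert-butyl(dimethyl)silyl]oxy}propan-2-yl]cyclopropyl]butanoate | COC(=O)CCC[C@@H]1C[C@H]1[C@H](C)CO[Si](C)(C)C(C)(C)C | intermediate
18 | methyl 4-[(1R,2R)-2-[(2S)-1-hydroxypropan-2-yl]cyclopropyl]butanoate | COC(=O)CCC[C@@H]1C[C@H]1[C@H](C)CO | intermediate
19 | methyl 4-[(1R,2R)-2-[(2S)-1-oxopropan-2-yl]cyclopropyl]butanoate | COC(=O)CCC[C@@H]1C[C@H]1[C@H](C)C=O | intermediate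
20 | methyl 4-[(1R,2R)-2-[(2S,3E)-4-iodobut-3-en-2-yl]cyclopropyl]butanoate | COC(=O)CCC[C@@H]1C[C@H]1[C@H](C)/C=C/I | intermediate
21 | (S)-citronellal, (3S)-3,7-dimethyloct-6-enal | CC(C)=CCC[C@H](C)CC=O | starting material
22 | (4S)-4,8-dimethylnon-7-en-1-yne | CC(C)=CCC[C@H](C)CC#C | intermediate
23 | [(4S)-4,8-dimethylnon-7-en-1-yn-1-yl]lithium | CC(C)=CCC[C@H](C)CC#C[Li] | intermediate
24 | [(4S)-4,8-dimethylnon-7-en-1-yn-1-yl]tri(propan-2-yl)silane | CC(C)=CCC[C@H](C)CC#C[Si](C(C)C)(C(C)C)C(C)C | intermediate
25 | (4S)-4-methyl-7-[tri(propan-2-yl)silyl]hept-6-ynal | O=CCC[C@H](C)CC#C[Si](C(C)C)(C(C)C)C(C)C | intermediate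
26 | (4S)-4-methyl-7-[tri(propan-2-yl)silyl]hept-6-yn-1-ol | OCCC[C@H](C)CC#C[Si](C(C)C)(C(C)C)C(C)C | intermediate
27 | [(4S)-7-iodo-4-methylhept-1-yn-1-yl]tri(propan-2-yl)silane | ICCC[C@H](C)CC#C[Si](C(C)C)(C(C)C)C(C)C | intermediate
28 | [(4S)-4-methylnona-1,8-diyn-1-yl]tri(propan-2-yl)silane | C#CCCC[C@H](C)CC#C[Si](C(C)C)(C(C)C)C(C)C | intermediate
29 | dimethyl[(1E,6S)-2,6-dimethyl-9-[tri(propan-2-yl)silyl]non-1-en-8-yn-1-yl]alumane | C[Al](C)/C=C(\C)CCC[C@H](C)CC#C[Si](C(C)C)(C(C)C)C(C)C | intermediate
30 | chloro[(1E,6S)-2,6-dimethyl-9-[tri(propan-2-yl)silyl]non-1-en-8-yn-1-yl]zinc | Cl[Zn]/C=C(\C)CCC[C@H](C)CC#C[Si](C(C)C)(C(C)C)C(C)C | intermediate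
31 | methyl 4-[(1R,2R)-2-[(2R,3E,5E,10S)-6,10-dimethyl-13-[tri(propan-2-yl)silyl]trideca-3,5-dien-12-yn-2-yl]cyclopropyl]butanoate | COC(=O)CCC[C@@H]1C[C@H]1[C@H](C)/C=C/C=C(\C)CCC[C@H](C)CC#C[Si](C(C)C)(C(C)C)C(C)C | intermediate
32 | silver acetylide of the target skeleton (33 with Ag in place of Br on C19) | COC(=O)CCC[C@@H]1C[C@H]1[C@H](C)/C=C/C=C(\C)CCC[C@H](C)CC#C[Ag] | intermediate
33 | methyl 4-[(1R,2R)-2-[(2R,3E,5E,10S)-13-bromo-6,10-dimethyltrideca-3,5-dien-12-yn-2-yl]cyclopropyl]butanoate | COC(=O)CCC[C@@H]1C[C@H]1[C@H](C)/C=C/C=C(\C)CCC[C@H](C)CC#CBr | target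

## Step count and least certain steps

Total: 20 steps. The longest linear sequence is 15 steps (steps 1–13, 19 and 20, from 1 and 2). The right half needs five steps (14–18) from 21 before the union.

**Step 4 (key step).** The likely failure is loss of the sulfonate before the ring closes. It can happen by displacement through the neighbouring amide oxygen, by base-induced elimination toward the allylic C8–H, or by fragmentation of the N-methoxy amide under strong base. The secondary C7 is also flanked by the branched C8, so substitution is slower than in unbranched cases. The fallback moves the closure to an ester enolate and sets out from hydroxy ester 5, taken from the perborate work-up of step 1 without lactonisation. It is mesylated at −20 °C (MsCl, Et3N) to methyl (4R,5R)-5-methyl-4-[(methylsulfonyl)oxy]hept-6-enoate F1. Treatment with NaN(SiMe3)2 in THF at −78 °C should close the ring to methyl (1R,2S)-2-[(2R)-but-3-en-2-yl]cyclopropane-1-carboxylate F2. F2 is converted with MeNHOMe·HCl and i-PrMgCl into Weinreb amide 10, where the route is rejoined.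

**Step 8.** The ylide carries a carboxylate β to phosphorus and can collapse by β-elimination of triphenylphosphine before it meets the aldehyde. The dianionic reagent is also poorly soluble, so incomplete olefination is the likely failure. The fallback builds the arm at the alcohol oxidation level. Aldehyde 14 is treated with the ylide from (3-hydroxypropyl)triphenylphosphonium bromide and two equivalents of n-BuLi to give (3Z)-4-[(1S,2R)-2-[(2S)-1-{[tert-butyl(dimethyl)silyl]oxy}propan-2-yl]cyclopropyl]but-3-en-1-ol F3. Diimide reduction gives 4-[(1R,2R)-2-[(2S)-1-{[tert-butyl(dimethyl)silyl]oxy}propan-2-yl]cyclopropyl]butan-1-ol F4. Oxidation with TEMPO and PhI(OAc)2 in aqueous MeCN gives 4-[(1R,2R)-2-[(2S)-1-{[tert-butyl(dimethyl)silyl]oxy}propan-2-yl]cyclopropyl]butanoic acid F5, and methylation with TMSCHN2 returns to 17.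

**Step 13.** The risks are incomplete E selectivity in the iodo-olefination and epimerisation at C8 while the α-branched aldehyde is handled. The fallback fixes the geometry by a syn hydrometalation. Aldehyde 19 is homologated with dimethyl (1-diazo-2-oxopropyl)phosphonate and K2CO3 in MeOH at 0 °C to methyl 4-[(1R,2R)-2-[(2S)-but-3-yn-2-yl]cyclopropyl]butanoate F6. Hydrozirconation with Cp2Zr(H)Cl followed by I2 then gives 20.

**Step 19.** Side reactions in the methylalumination are possible: metalation of the terminal C–H, imperfect regiocontrol and slow attack on the silyl alkyne. In the one-pot coupling, slow transfer from aluminium to zinc to palladium could lead to protodemetalation or homocoupling and waste the advanced iodide 20. The fallback isolates and purifies the right-half partner. The methylalumination of 28 is quenched with I2 to give [(4S,8E)-9-iodo-4,8-dimethylnon-8-en-1-yn-1-yl]tri(propan-2-yl)silane F7. Iodine–lithium exchange with t-BuLi at −78 °C and trapping with 2-isopropoxy-4,4,5,5-tetramethyl-1,3,2-dioxaborolane gives [(4S,8E)-4,8-dimethyl-9-(4,4,5,5-tetramethyl-1,3,2-dioxaborolan-2-yl)non-8-en-1-yn-1-yl]tri(propan-2-yl)silane F8. Suzuki–Miyaura coupling of F8 with 20 (Pd(PPh3)4, K3PO4, THF/H2O) rejoins the route at 31.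

**Step 20.** N-Bromosuccinimide may brominate the electron-rich diene in competition with the silver acetylide, or the bulky silyl group may be cleaved incompletely. The fallback separates the two events. Compound 31 is desilylated with Bu4NF buffered with AcOH in THF at 0 °C to methyl 4-[(1R,2R)-2-[(2R,3E,5E,10S)-6,10-dimethyltrideca-3,5-dien-12-yn-2-yl]cyclopropyl]butanoate F9. F9 is then brominated with N-bromosuccinimide and catalytic AgNO3 in acetone, where the acetylide forms only catalytically, to give 33.

## Further compounds

F1 | step 4 | methyl (4R,5R)-5-methyl-4-[(methylsulfonyl)oxy]hept-6-enoate | COC(=O)CC[C@@H](OS(C)(=O)=O)[C@H](C)C=C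
F2 | step 4 | methyl (1R,2S)-2-[(2R)-but-3-en-2-yl]cyclopropane-1-carboxylate | COC(=O)[C@@H]1C[C@H]1[C@H](C)C=C
F3 | step 8 | (3Z)-4-[(1S,2R)-2-[(2S)-1-{[tert-butyl(dimethyl)silyl]oxy}propan-2-yl]cyclopropyl]but-3-en-1-ol | OCC/C=C\[C@@H]1C[C@H]1[C@H](C)CO[Si](C)(C)C(C)(C)C
F4 | step 8 | 4-[(1R,2R)-2-[(2S)-1-{[tert-butyl(dimethyl)silyl]oxy}propan-2-yl]cyclopropyl]butan-1-ol | OCCCC[C@@H]1C[C@H]1[C@H](C)CO[Si](C)(C)C(C)(C)C
F5 | step 8 | 4-[(1R,2R)-2-[(2S)-1-{[tert-butyl(dimethyl)silyl]oxy}propan-2-yl]cyclopropyl]butanoic acid | OC(=O)CCC[C@@H]1C[C@H]1[C@H](C)CO[Si](C)(C)C(C)(C)C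
F6 | step 13 | methyl 4-[(1R,2R)-2-[(2S)-but-3-yn-2-yl]cyclopropyl]butanoate | COC(=O)CCC[C@@H]1C[C@H]1[C@H](C)C#C
F7 | step 19 | [(4S,8E)-9-iodo-4,8-dimethylnon-8-en-1-yn-1-yl]tri(propan-2-yl)silane | I/C=C(\C)CCC[C@H](C)CC#C[Si](C(C)C)(C(C)C)C(C)C
F8 | step 19 | [(4S,8E)-4,8-dimethyl-9-(4,4,5,5-tetramethyl-1,3,2-dioxaborolan-2-yl)non-8-en-1-yn-1-yl]tri(propan-2-yl)silane | CC1(C)OB(/C=C(\C)CCC[C@H](C)CC#C[Si](C(C)C)(C(C)C)C(C)C)OC1(C)C
F9 | step 20 | methyl 4-[(1R,2R)-2-[(2R,3E,5E,10S)-6,10-dimethyltrideca-3,5-dien-12-yn-2-yl]cyclopropyl]butanoate | COC(=O)CCC[C@@H]1C[C@H]1[C@H](C)/C=C/C=C(\C)CCC[C@H](C)CC#C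
A1 | alternative 1 | methyl 4-[(1R,2R)-2-[(2R,3E)-6,6-dibromohexa-3,5-dien-2-yl]cyclopropyl]butanoate | COC(=O)CCC[C@@H]1C[C@H]1[C@H](C)/C=C/C=C(Br)Br
A2 | alternative 1 | iodo[(4S)-4-methyl-7-(trimethylsilyl)hept-6-yn-1-yl]zinc | I[Zn]CCC[C@H](C)CC#C[Si](C)(C)C
A3 | alternative 1 | methyl 4-[(1R,2R)-2-[(2R,3E,5E,10S)-6,10-dimethyl-13-(trimethylsilyl)trideca-3,5-dien-12-yn-2-yl]cyclopropyl]butanoate | COC(=O)CCC[C@@H]1C[C@H]1[C@H](C)/C=C/C=C(\C)CCC[C@H](C)CC#C[Si](C)(C)C
A4 | alternative 2 | methyl (5E)-7-hydroxyhept-5-enoate | COC(=O)CCC/C=C/CO
A5 | alternative 2 | methyl 4-[(1R,2R)-2-(hydroxymethyl)cyclopropyl]butanoate | COC(=O)CCC[C@@H]1C[C@H]1CO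
A6 | alternative 3 | 2-[(1R,2R)-2-(4-{[tert-butyl(dimethyl)silyl]oxy}butyl)cyclopropyl]-4,4,5,5-tetramethyl-1,3,2-dioxaborolane | CC(C)(C)[Si](C)(C)OCCCC[C@@H]1C[C@H]1B1OC(C)(C)C(C)(C)O1
A7 | alternative 3 | tert-butyl(dimethyl){4-[(1R,2R)-2-[(2R)-but-3-en-2-yl]cyclopropyl]butoxy}silane | CC(C)(C)[Si](C)(C)OCCCC[C@@H]1C[C@H]1[C@H](C)C=C
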